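## Analysis of the target

The target is a monocyclic ten-membered lactone (ring oxygen plus C1–C9). C1 is the lactone carbonyl, C2 carries an acyloxy group, C3 and C4 are methylenes, C5=C6 is an E alkene, C7 and C8 are free carbinols, and C9 bears the ring oxygen and the propyl group C10–C12. The C2 oxygen is esterified by one carboxyl of (2E,4E)-muconic acid; the other carboxyl is free.

There are four stereocentres: 2R, 7R, 8S and 9R. C7–C9 form a contiguous triol unit (C7/C8 threo, C8/C9 erythro) that matches C2–C4 of D-arabinose when C6 is taken as the sugar C1. C2 is separated from this triad by C3–C6 and cannot be controlled from it.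

Sensitive features are the strained lactone next to two free hydroxyls (acyl migration to C8–O or C7–O), the allylic C7–O bond, the C2–H (alpha to C1 and acyloxy-substituted), and the dienoate, which is both a Michael acceptor and an activated ester. The difficulties are closing a ten-membered ring that holds an E alkene, setting C2 without help from the other centres, and telling four oxygens and two carboxyls apart.

The strategy rests on the C1(=O)–C2(O-acyl) unit. An alpha-acyloxy carbonyl group is the signature of a Passerini reaction: C2 from an aldehyde, the acyl group from a carboxylic acid, C1 from an isocyanide carbon.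

## Retrosynthetic reasoning

**24 to 23.** The C7/C8 diol and the terminal carboxyl of target 24 are unmasked last, from lactone 23 (C7/C8 acetonide, tert-butyl ester). Both masks fall to one acidic operation, so no skeletal bond is made at the end and the free diol never meets base.

**23 to 22 (and 21).** The C1–O bond to the C9 oxygen is cut. C9–OH is the one hydroxyl that can be freed alone (a single silyl ether in 21), and cutting here opens the ring to a chain whose C1 is the amide left by a Passerini reaction. The forward step must make the hindered C9 alcohol of hydroxy amide 22 displace 2-amino-6-bromopyridine 17 from C1 in a ten-membered closure. This is the least precedented step of the route.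

**21 to 14 + 16 + 19.** The C1–C2 bond and the C2–O ester bond are cut together. This gives aldehyde 14 (C2–C12), half ester 16 and isocyanide 19. One step then delivers C1, the C2 stereocentre and the complete side chain, and no ring hydroxyl needs late acylation. The forward reaction needs control of the aldehyde face by a chiral acid catalyst, because C7–C9 are too remote to help.

**16 and 19.** Half ester 16 comes from diacid 15 by esterifying one carboxyl. Isocyanide 19 comes from formamide 18 and amine 17; the electron-poor pyridyl group is what later makes the amide a leaving group.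

**14 to 13 to 10 + 11, and 10 to 9.** Aldehyde 14 is the reduction product of ester 13. Ester 13 is a gamma,delta-unsaturated ester, the retron of a Claisen rearrangement of allylic alcohol 10 with orthoester 11. This cuts C3–C4 and sets the E C5=C6 alkene through a chair transition state. Alcohol 10 is cut at C5–C6 to aldehyde 9 and a vinyl nucleophile; its carbinol configuration is irrelevant.

**9 back to 1.** Aldehyde 9 is unmasked from dithioacetal 8, the silyl ether of alcohol 7. Alcohol 7 is cut at C10–C11 to epoxide 6 and an ethyl nucleophile. The epoxide opening releases C9–OH alone, so the C9 oxygen is differentiated from C7–O and C8–O without extra steps. Epoxide 6 comes from diol 4, and 4 from bis-acetonide 3 by hydrolysis of the terminal acetal only. Bis-acetonide 3 comes from dithioacetal 2 and D-arabinose 1, which supplies C6–C10 and all three stereocentres C7–C9.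

## Alternatives that were turned down

**Alternative 1:** The ring is released from a bicycle instead of being closed. The bond cut in the forward direction is C1–C6 of the trans-fused lactol A1 (two six-membered rings sharing C1–C6, C1 a hemiketal carbon bound to the C9 oxygen, an equatorial tributylstannyl group on C5). Pb(OAc)4 would oxidise the C1 hydroxyl; as C1–C6 breaks, the anti-periplanar C5–Sn bond supplies the electrons for the C5=C6 alkene. Lactone carbonyl, E alkene and ring of A2 would appear together.
- For: no medium-ring cyclisation has to be won, and the alkene geometry follows stereospecifically from the C5/C6 configuration. On both points it is stronger than the chosen route, whose lactonisation is unproven.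
- Against: A1 needs seven stereocentres, three of them (C1, C5, C6) only to be destroyed, on a carbocycle with no obvious chiral-pool origin. Stoichiometric tin and lead are required. After A2 the side chain still costs desilylation, acylation with 16 and two oxidative debenzylations beside a dienoate.
- In its place the chosen route offers three stereocentres from 1, the fourth centre and the side chain from one step, and a much shorter sequence.

**Alternative 2:** Cutting the C4–C5 single bond leads to ester A3. In A3 the C9 oxygen already carries the acyl unit (a 2-alkoxybut-3-enoate, C1–C4) and C5 is an E-alkenyl iodide. Hydroboration of the terminal C3=C4 alkene with 9-BBN and intramolecular B-alkyl Suzuki–Miyaura coupling under PdCl2(dppf) would form C4–C5 and the ring of A4 with retention of alkene geometry.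
- For: the ester bond is made intermolecularly, the E geometry is fixed before cyclisation, and this coupling type is established for larger rings. Its precedent for the bond type is better than that of the chosen lactonisation.
- Against: the beta,gamma-unsaturated alpha-alkoxy ester of A3 can slide into conjugation, with loss of C2, under the aqueous base the coupling needs. The ten-membered closure competes with beta-hydride elimination and dimerisation. A4 is still three operations from 24 (PMB removal, acylation, acetonide hydrolysis).
- It shares the medium-ring risk; the chosen route answers with convergence and with C2 and the side chain arriving together.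

**Alternative 3:** Cutting C6–C7 gives ester A5, with an E-alkenyl iodide at C6 and an aldehyde at C7. CrCl2 with catalytic NiCl2 would insert into the C–I bond, and the resulting carbon–chromium bond (trivalent chromium) would add to the aldehyde. This closes the ring to A6 and creates the C7 carbinol.
- For: closures of this type have been used for ten-membered lactones and tolerate esters and silyl ethers. On the ring-forming step it is the best precedented of the four options and clearly stronger than the chosen lactonisation.
- Against: C7 is created in the cyclisation under substrate control only, and its sense relative to the C8 silyloxy group is not assured. The alpha-silyloxy aldehyde of A5 can epimerise at C8. A large excess of a divalent chromium salt is needed. The free C7 hydroxyl of A6 must be protected before the C2 PMB ether is exchanged for the muconate, so about five steps follow ring closure.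
- The chosen route takes C7 from the sugar, never has to tell C7–OH from C2–OH, and ends three steps after its key step.

Key step: step 14

Assumption: one enantiomer of the phosphoric acid of step 14 is taken to direct the isocyanide to the Si face of C2 (giving 2R); a first run settles the choice.

## Route

Step 1
Reactants: 1 D-arabinose
Product: 2 D-arabinose diethyl dithioacetal
Conditions: EtSH, conc. HCl, 0 °C
Reagents that add atoms: ethanethiol, CCS
Why: Acid-catalysed dithioacetalisation opens the hemiacetal and masks the future C6 aldehyde; the hydroxyls and the three stereocentres are not touched.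

Step 2
Reactants: 2 D-arabinose diethyl dithioacetal
Product: 3 2,3:4,5-di-O-isopropylidene-D-arabinose diethyl dithioacetal
Conditions: Me2C(OMe)2, TsOH (cat.), DMF, rt
Reagents that add atoms: 2,2-dimethoxypropane, COC(C)(C)OC
Why: Thermodynamic acetonation; the threo 2,3-diol closes a trans-dioxolane and the terminal 4,5-diol a second one, the favoured pairing for an arabino tetraol.

Step 3
Reactants: 3 2,3:4,5-di-O-isopropylidene-D-arabinose diethyl dithioacetal
Product: 4 2,3-O-isopropylidene-D-arabinose diethyl dithioacetal (4,5-diol)
Conditions: 70% aq. AcOH, 40 °C, stopped after loss of one acetal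
Reagents that add atoms: none
Why: Selective acetal hydrolysis; a terminal dioxolane hydrolyses faster than a trans-4,5-disubstituted one, and the dithioacetal is inert to aqueous acetic acid.

Step 4
Reactants: 4 2,3-O-isopropylidene-D-arabinose diethyl dithioacetal
Product: 6 4,5-anhydro-2,3-O-isopropylidene-D-arabinose diethyl dithioacetal (terminal epoxide), via primary tosylate 5 (not isolated)
Conditions: TsCl, Et3N, Bu2SnO (cat.), CH2Cl2, 0 °C; then K2CO3, MeOH, rt
Reagents that add atoms: p-toluenesulfonyl chloride, Cc1ccc(cc1)S(Cl)(=O)=O (its atoms are held by 5 and leave again on closure to 6)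
Why: Tin-mediated selective sulfonylation of the primary hydroxyl, then intramolecular Williamson closure; the C–O bond at the future C9 is not broken, so its configuration is retained.

Step 5
Reactants: 6 4,5-anhydro-2,3-O-isopropylidene-D-arabinose diethyl dithioacetal
Product: 7 5,6,7-trideoxy-2,3-O-isopropylidene-D-arabino-heptose diethyl dithioacetal (C9 carbinol with the propyl chain)
Conditions: EtMgBr, CuI (10 mol %), THF, −40 → −20 °C; aq. NH4Cl
Reagents that add atoms: ethylmagnesium bromide, CC[Mg]Br
Why: Copper-catalysed SN2 opening of the terminal epoxide at its CH2 carbon completes C10–C12 and frees only the C9 hydroxyl; the dithioacetal and acetal are inert.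

Step 6
Reactants: 7 5,6,7-trideoxy-2,3-O-isopropylidene-D-arabino-heptose diethyl dithioacetal
Product: 8 4-O-tert-butyldimethylsilyl ether of 7 (C9 OTBS)
Conditions: TBSOTf, 2,6-lutidine, CH2Cl2, −78 → 0 °C
Reagents that add atoms: tert-butyldimethylsilyl trifluoromethanesulfonate, CC(C)(C)[Si](C)(C)OS(=O)(=O)C(F)(F)F
Why: Silylation of a hindered secondary alcohol with a silyl triflate; it marks C9–O as the one oxygen to be released later by fluoride.

Step 7
Reactants: 8 C9-OTBS dithioacetal
Product: 9 C6 aldehyde (C6–C12; C7/C8 acetonide; C9 OTBS)
Conditions: I2, NaHCO3, acetone/H2O, 0 °C; aq. Na2S2O3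
Reagents that add atoms: water, O
Why: Buffered oxidative hydrolysis of the dithioacetal, placed before any alkene is present; the trans-dioxolane holds C7, since its epimer would be the less stable cis-acetal.

Step 8
Reactants: 9 C6 aldehyde
Product: 10 allylic alcohol (C4–C12; both C6 epimers)
Conditions: CH2=CHMgBr, THF, −78 °C; aq. NH4Cl
Reagents that add atoms: vinylmagnesium bromide, C=C[Mg]Br
Why: Grignard 1,2-addition; the new C6 carbinol centre is destroyed in the next step, so both epimers are carried on together.

Step 9
Reactants: 10 allylic alcohol (C6 epimers); 11 triethyl orthoacetate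
Product: 13 ethyl (E)-ester of the C2–C12 chain (C2 ester carbon; C5=C6 E; C7/C8 acetonide; C9 OTBS), via mixed ketene acetal 12 (not isolated)
Conditions: MeC(OEt)3 (excess), EtCO2H (cat.), 135 °C, EtOH distilled off
Reagents that add atoms: none
Why: Johnson–Claisen rearrangement; the [3,3] shift through a chair with the bulky C7 substituent equatorial forms C3–C4 and should give the E C5=C6 alkene from either C6 epimer.

Step 10
Reactants: 13 ethyl (E)-ester
Product: 14 (E)-4-enal carrying C2–C12 (C7 R, C8 S, C9 R; C7/C8 acetonide; C9 OTBS)
Conditions: iBu2AlH (1.1 equiv), CH2Cl2, −78 °C; MeOH, then aq. potassium sodium tartrate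
Reagents that add atoms: none
Why: Partial reduction of the ester; the tetrahedral aluminium alkoxide persists at low temperature and releases the aldehyde only on work-up.

Step 11
Reactants: 15 (2E,4E)-muconic acid
Product: 16 mono-tert-butyl (2E,4E)-muconate
Conditions: Me2NCH(OtBu)2 (1.0 equiv, slow addition), DMF/toluene, 80 °C; NaHCO3 extraction, acidification
Reagents that add atoms: N,N-dimethylformamide di-tert-butyl acetal, CN(C)C(OC(C)(C)C)OC(C)(C)C
Why: O-alkylation of a carboxylate by the amide acetal; one equivalent should give a statistical mixture from which the half ester is separated by extraction (the diester stays neutral, the diacid is recovered).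

Step 12
Reactants: 17 2-amino-6-bromopyridine
Product: 18 N-(6-bromopyridin-2-yl)formamide
Conditions: HCO2H, Ac2O (premixed), THF, 0 °C → rt
Reagents that add atoms: formic acid, OC=O (delivered as acetic formic anhydride, CC(=O)OC=O, formed from it with acetic anhydride)
Why: N-formylation by the mixed anhydride, which transfers the formyl group because its carbonyl is the more electrophilic one; this suits the weakly nucleophilic aminopyridine.

Step 13
Reactants: 18 N-(6-bromopyridin-2-yl)formamide
Product: 19 2-bromo-6-isocyanopyridine
Conditions: POCl3, Et3N, CH2Cl2, −20 → 0 °C; aq. Na2CO3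
Reagents that add atoms: none
Why: Dehydration of an N-aryl formamide to the isocyanide through its O-phosphorylated imidate.

Step 14
Reactants: 14 (E)-4-enal; 16 mono-tert-butyl (2E,4E)-muconate; 19 2-bromo-6-isocyanopyridine
Product: 21 (2R)-alpha-acyloxy N-(6-bromopyridin-2-yl) amide with the full side chain (C7/C8 acetonide; C9 OTBS), via O-acyl imidate 20 (not isolated)
Conditions: 3,3'-bis(2,4,6-triisopropylphenyl)-1,1'-binaphthyl-2,2'-diyl hydrogen phosphate (10 mol %, the enantiomer that gives 21), 16 and 19 (1.2 equiv each), 4 Å MS, CHCl3, 0 °C → rt
Reagents that add atoms: none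
Why: This is a Passerini three-component reaction under chiral Brønsted acid catalysis, and the closest known type is the phosphoric acid-catalysed enantioselective Passerini reaction of unbranched aliphatic aldehydes with carboxylic acids and isocyanides. The phosphoric acid pairs with acid 16 through two hydrogen bonds and this pair activates the carbonyl of 14; the isocyanide carbon of 19 (the future C1) adds to C2, the nitrilium ion is captured by the muconate carboxylate to give imidate 20, and a Mumm-type acyl shift to the C2 hydroxyl gives 21. No ring is closed. The only new stereocentre is C2 and the catalyst controls it: its 3,3'-aryl groups shield one face so that the isocyanide attacks the Si face of the aldehyde, which corresponds to 2R, while the C7–C9 centres lie five bonds away and should neither help nor hinder. The step needs facial selectivity at C2, and because C7–C9 are already fixed any minor C2 epimer is a separable diastereomer. It also needs chemoselectivity for the aldehyde over the dienoate, which is secured because isocyanides do not add to Michael acceptors. The low nucleophilicity of the electron-poor isocyanide should slow the uncatalysed background reaction, and the acetal and silyl ether should tolerate the weak acid under anhydrous conditions.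

Step 15
Reactants: 21 Passerini adduct
Product: 22 C9-hydroxy amide (C2 muconate; C7/C8 acetonide; configuration unchanged)
Conditions: HF·pyridine, pyridine, THF, 0 °C → rt
Reagents that add atoms: none
Why: Fluoride-driven desilylation under buffered, non-basic conditions, which should spare the acetal, the tert-butyl ester and the base-sensitive alpha-acyloxy amide.

Step 16
Reactants: 22 C9-hydroxy amide
Product: 23 ten-membered lactone (C7/C8 acetonide; C2 tert-butyl muconate; configuration unchanged)
Conditions: Zn(OTf)2 (1.5 equiv), iPr2NEt (3 equiv), toluene/MeCN, 2 mM (slow addition of 22), 80 °C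
Reagents that add atoms: none
Why: Proposed new method: divalent zinc should bind the pyridine nitrogen and the amide oxygen of 22 in a six-membered chelate, which raises the electrophilicity of C1 and makes 2-amino-6-bromopyridine a leaving group, while the C9 hydroxyl, held on the same metal as a zinc alkoxide with the amine base, attacks C1 in an exo-trig acyl substitution that closes the lactone; the closest known reactions are the intermolecular alcoholysis of N-(6-bromopyridin-2-yl) amides and the zinc-catalysed pyridine-directed alcoholysis of N-(pyridin-2-yl) amides, neither shown for a medium ring, and the E alkene and the trans-disubstituted dioxolane are relied on to limit the chain's freedom at high dilution (the amine base also buffers the acetal and tert-butyl ester against triflic acid).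

Step 17
Reactants: 23 ten-membered lactone
Product: 24 target, (2R,7R,8S,9R)-lactone with free C7/C8 diol and free muconic half acid
Conditions: CF3CO2H/H2O/CH2Cl2, 0 °C → rt; evaporation, brief stirring in aq. MeCN
Reagents that add atoms: none
Why: Acid-catalysed hydrolysis of the dioxolane and cleavage of the tert-butyl ester through the tert-butyl cation occur in one operation; no bond to a stereocentre is broken and both remaining esters are stable to cold acid.

## Compound list

1 | D-arabinose (drawn as the open-chain aldehyde) | O=C[C@@H](O)[C@H](O)[C@H](O)CO | starting material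
2 | D-arabinose diethyl dithioacetal | CCSC(SCC)[C@@H](O)[C@H](O)[C@H](O)CO | intermediate
3 | 2,3:4,5-di-O-isopropylidene-D-arabinose diethyl dithioacetal | CCSC(SCC)[C@H]1OC(C)(C)O[C@@H]1[C@H]2COC(C)(C)O2 | intermediate
4 | 2,3-O-isopropylidene-D-arabinose diethyl dithioacetal | CCSC(SCC)[C@H]1OC(C)(C)O[C@@H]1[C@H](O)CO | intermediate
5 | 2,3-O-isopropylidene-5-O-tosyl-D-arabinose diethyl dithioacetal | CCSC(SCC)[C@H]1OC(C)(C)O[C@@H]1[C@H](O)COS(=O)(=O)c2ccc(C)cc2 | intermediate (not isolated)
6 | 4,5-anhydro-2,3-O-isopropylidene-D-arabinose diethyl dithioacetal | CCSC(SCC)[C@H]1OC(C)(C)O[C@@H]1[C@H]2CO2 | intermediate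
7 | 5,6,7-trideoxy-2,3-O-isopropylidene-D-arabino-heptose diethyl dithioacetal | CCC[C@@H](O)[C@H]1OC(C)(C)O[C@@H]1C(SCC)SCC | intermediate
8 | 4-O-TBS ether of 7 (C9 OTBS) | CCC[C@@H](O[Si](C)(C)C(C)(C)C)[C@H]1OC(C)(C)O[C@@H]1C(SCC)SCC | intermediate
9 | C6 aldehyde (C6–C12; C7/C8 acetonide; C9 OTBS) | CCC[C@@H](O[Si](C)(C)C(C)(C)C)[C@H]1OC(C)(C)O[C@@H]1C=O | intermediate
10 | allylic alcohol, C4–C12, both C6 epimers | CCC[C@@H](O[Si](C)(C)C(C)(C)C)[C@H]1OC(C)(C)O[C@@H]1C(O)C=C | intermediate
11 | triethyl orthoacetate | CCOC(C)(OCC)OCC | starting material
12 | mixed ethyl ketene acetal of 10 | CCC[C@@H](O[Si](C)(C)C(C)(C)C)[C@H]1OC(C)(C)O[C@@H]1C(OC(=C)OCC)C=C | intermediate (not isolated)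
13 | ethyl (E)-ester of the C2–C12 chain | CCC[C@@H](O[Si](C)(C)C(C)(C)C)[C@H]1OC(C)(C)O[C@@H]1/C=C/CCC(=O)OCC | intermediate
14 | (E)-4-enal carrying C2–C12 (C7 R, C8 S, C9 R) | CCC[C@@H](O[Si](C)(C)C(C)(C)C)[C@H]1OC(C)(C)O[C@@H]1/C=C/CCC=O | intermediate
15 | (2E,4E)-muconic acid | OC(=O)/C=C/C=C/C(=O)O | starting material
16 | mono-tert-butyl (2E,4E)-muconate | OC(=O)/C=C/C=C/C(=O)OC(C)(C)C | intermediate
17 | 2-amino-6-bromopyridine | Nc1cccc(Br)n1 | starting material
18 | N-(6-bromopyridin-2-yl)formamide | O=CNc1cccc(Br)n1 | intermediate
19 | 2-bromo-6-isocyanopyridine | [C-]#[N+]c1cccc(Br)n1 | intermediate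
20 | O-acyl imidate (Passerini alpha-adduct; C2 OH) | CCC[C@@H](O[Si](C)(C)C(C)(C)C)[C@H]1OC(C)(C)O[C@@H]1/C=C/CC[C@@H](O)C(OC(=O)/C=C/C=C/C(=O)OC(C)(C)C)=Nc2cccc(Br)n2 | intermediate (not isolated)
21 | (2R)-alpha-acyloxy N-(6-bromopyridin-2-yl) amide | CCC[C@@H](O[Si](C)(C)C(C)(C)C)[C@H]1OC(C)(C)O[C@@H]1/C=C/CC[C@@H](OC(=O)/C=C/C=C/C(=O)OC(C)(C)C)C(=O)Nc2cccc(Br)n2 | intermediate
22 | C9-hydroxy amide | CCC[C@@H](O)[C@H]1OC(C)(C)O[C@@H]1/C=C/CC[C@@H](OC(=O)/C=C/C=C/C(=O)OC(C)(C)C)C(=O)Nc2cccc(Br)n2 | intermediate
23 | ten-membered lactone, C7/C8 acetonide, tert-butyl muconate | CCC[C@H]1OC(=O)[C@H](OC(=O)/C=C/C=C/C(=O)OC(C)(C)C)CC/C=C/[C@H]2OC(C)(C)O[C@H]12 | intermediate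
24 | target | CCC[C@H]1OC(=O)[C@H](OC(=O)/C=C/C=C/C(=O)O)CC/C=C/[C@@H](O)[C@@H]1O | target

## Step count and risk

Total: 17 steps. Longest linear sequence: 14 steps (steps 1–10, then 14–17).

**Step 16 (lactonisation).** Most likely failure: the chelated amide is not electrophilic enough for a hindered secondary alkoxide across a ten-membered transition state, so intermolecular oligomerisation or base-induced epimerisation at C2 takes over. Fallback with known chemistry, from 21 back to 23:
- Boc2O/DMAP acylates the amide nitrogen to give N-Boc imide F1.
- Its twisted, doubly acylated nitrogen makes C1 an acyl donor towards allyl alcohol (K3PO4, THF), giving allyl ester F2.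
- HF·pyridine frees C9–OH to give hydroxy allyl ester F3.
- Pd(PPh3)4/morpholine removes the allyl group to give seco acid F4.
- 2-Methyl-6-nitrobenzoic anhydride/DMAP at high dilution closes the lactone to 23.

**Step 14 (key step).** Most likely failure: poor facial selectivity, because the uncatalysed pathway competes or the pyridyl isocyanide and product amide bind the catalyst, together with slow conversion of the weakly nucleophilic isocyanide. Fallback, from 14 back to 21:
- 14 and 19 with CF3CO2H/pyridine in CH2Cl2 (the Passerini variant with trifluoroacetic acid as acid component) give trifluoroacetate F5.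
- Bicarbonate work-up hydrolyses it to hydroxy amide F6 as both C2 epimers.
- Dess–Martin oxidation gives alpha-keto amide F7.
- Asymmetric transfer hydrogenation with RuCl(p-cymene)(TsDPEN) and HCO2H/Et3N sets C2 under reagent control to give (2R)-hydroxy amide F8; the catalyst antipode is chosen on the first run.
- Carbodiimide/DMAP esterification with 16 gives 21.

**Step 17 (global deprotection).** Most likely failure: acid-promoted ionisation at the allylic C7–O bond, or ring contraction by acyl migration once C8–OH is free, before the slower tert-butyl cleavage is complete. Fallback, from 23 to 24: TMSOTf/2,6-lutidine in CH2Cl2 cleaves the tert-butyl ester without protic acid and gives, after aqueous work-up, acetonide acid F9. The dioxolane is then removed separately with CeCl3·7H2O/oxalic acid in MeCN.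

**Step 9 (Johnson–Claisen).** Most likely failure: erosion of E selectivity if the chair preference is weak, and acid-induced silyl or acetal loss at 135 °C. Fallback, from 9 directly to 13 by a Julia–Kocienski olefination:
- Ethyl 4-bromobutanoate and 1-phenyl-1H-tetrazole-5-thiol (K2CO3, acetone) give sulfide F10.
- H2O2/(NH4)6Mo7O24 oxidises it to sulfone F11.
- F11 and 9 with KN(SiMe3)2 in DME at −60 °C give 13, the E geometry arising from the anti addition–elimination pathway.

**Step 11 (half ester).** Most likely failure: over-esterification, because the sparingly soluble diacid reacts more slowly than the dissolved half ester. Fallback, from 15 back to 16: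
- MeOH/H2SO4 gives dimethyl muconate F12.
- One equivalent of KOH in MeOH gives monomethyl muconate F13; the first carboxylate deactivates the vinylogous second ester, so hydrolysis should stop there.
- Excess Me2NCH(OtBu)2 gives methyl tert-butyl muconate F14.
- LiOH in THF/H2O at 0 °C cleaves only the methyl ester to give 16.

## Further compounds

F1 | step 16 | N-Boc imide of 21 | CCC[C@@H](O[Si](C)(C)C(C)(C)C)[C@H]1OC(C)(C)O[C@@H]1/C=C/CC[C@@H](OC(=O)/C=C/C=C/C(=O)OC(C)(C)C)C(=O)N(C(=O)OC(C)(C)C)c2cccc(Br)n2
F2 | step 16 | allyl ester (C2 muconate; C7/C8 acetonide; C9 OTBS) | CCC[C@@H](O[Si](C)(C)C(C)(C)C)[C@H]1OC(C)(C)O[C@@H]1/C=C/CC[C@@H](OC(=O)/C=C/C=C/C(=O)OC(C)(C)C)C(=O)OCC=C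
F3 | step 16 | hydroxy allyl ester (C9 OH) | CCC[C@@H](O)[C@H]1OC(C)(C)O[C@@H]1/C=C/CC[C@@H](OC(=O)/C=C/C=C/C(=O)OC(C)(C)C)C(=O)OCC=C
F4 | step 16 | seco acid (C1 CO2H; C9 OH) | CCC[C@@H](O)[C@H]1OC(C)(C)O[C@@H]1/C=C/CC[C@@H](OC(=O)/C=C/C=C/C(=O)OC(C)(C)C)C(=O)O
F5 | step 14 | C2 trifluoroacetate of the hydroxy amide (C2 epimers) | CCC[C@@H](O[Si](C)(C)C(C)(C)C)[C@H]1OC(C)(C)O[C@@H]1/C=C/CCC(OC(=O)C(F)(F)F)C(=O)Nc2cccc(Br)n2
F6 | step 14 | alpha-hydroxy amide (C2 epimers) | CCC[C@@H](O[Si](C)(C)C(C)(C)C)[C@H]1OC(C)(C)O[C@@H]1/C=C/CCC(O)C(=O)Nc2cccc(Br)n2
F7 | step 14 | alpha-keto amide | CCC[C@@H](O[Si](C)(C)C(C)(C)C)[C@H]1OC(C)(C)O[C@@H]1/C=C/CCC(=O)C(=O)Nc2cccc(Br)n2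
F8 | step 14 | (2R)-alpha-hydroxy amide | CCC[C@@H](O[Si](C)(C)C(C)(C)C)[C@H]1OC(C)(C)O[C@@H]1/C=C/CC[C@@H](O)C(=O)Nc2cccc(Br)n2
F9 | step 17 | acetonide acid (lactone with free muconic half acid) | CCC[C@H]1OC(=O)[C@H](OC(=O)/C=C/C=C/C(=O)O)CC/C=C/[C@H]2OC(C)(C)O[C@H]12
F10 | step 9 | ethyl 4-[(1-phenyl-1H-tetrazol-5-yl)sulfanyl]butanoate | CCOC(=O)CCCSc1nnnn1-c2ccccc2
F11 | step 9 | ethyl 4-[(1-phenyl-1H-tetrazol-5-yl)sulfonyl]butanoate | CCOC(=O)CCCS(=O)(=O)c1nnnn1-c2ccccc2
F12 | step 11 | dimethyl (2E,4E)-muconate | COC(=O)/C=C/C=C/C(=O)OC
F13 | step 11 | monomethyl (2E,4E)-muconate | COC(=O)/C=C/C=C/C(=O)O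
F14 | step 11 | methyl tert-butyl (2E,4E)-muconate | COC(=O)/C=C/C=C/C(=O)OC(C)(C)C
A1 | alternative 1 | trans-fused bicyclic lactol (C1 hemiketal; C5 equatorial SnBu3; C2 OTBS; C7 and C8 OPMB; C9 propyl) | CCC[C@H]1O[C@@]2(O)[C@H](O[Si](C)(C)C(C)(C)C)CC[C@@H]([Sn](CCCC)(CCCC)CCCC)[C@@H]2[C@@H](OCc3ccc(OC)cc3)[C@@H]1OCc4ccc(OC)cc4
A2 | alternative 1 | ten-membered E-ene lactone (C2 OTBS; C7 and C8 OPMB) | CCC[C@H]1OC(=O)[C@H](O[Si](C)(C)C(C)(C)C)CC/C=C/[C@@H](OCc2ccc(OC)cc2)[C@@H]1OCc3ccc(OC)cc3
A3 | alternative 2 | C9 ester of (R)-2-(PMB-oxy)but-3-enoic acid with the E-alkenyl iodide at C5 (C7/C8 acetonide) | CCC[C@@H](OC(=O)[C@H](OCc1ccc(OC)cc1)C=C)[C@H]2OC(C)(C)O[C@@H]2/C=C/I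
A4 | alternative 2 | ten-membered E-ene lactone (C2 OPMB; C7/C8 acetonide) | CCC[C@H]1OC(=O)[C@H](OCc2ccc(OC)cc2)CC/C=C/[C@H]3OC(C)(C)O[C@H]13
A5 | alternative 3 | C9 ester with the E-alkenyl iodide at C6 and the C7 aldehyde (C2 OPMB; C8 OTBS) | CCC[C@@H](OC(=O)[C@H](OCc1ccc(OC)cc1)CC/C=C/I)[C@@H](O[Si](C)(C)C(C)(C)C)C=O
A6 | alternative 3 | ten-membered E-ene lactone with free C7 hydroxyl (C2 OPMB; C8 OTBS) | CCC[C@H]1OC(=O)[C@H](OCc2ccc(OC)cc2)CC/C=C/[C@@H](O)[C@@H]1O[Si](C)(C)C(C)(C)C
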